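**Retrosynthetic overview**

1. Atom labels used below: C1 = CH carrying the 2-methylpropanoyl group; C2 = the ketone next to it; C3 = the O-bearing quaternary carbon; C4 = the ring ketone; C5 = the quaternary carbon between C4 and the lactone carbonyl C9; C6, C7, C8 = CH2, CH(prenyl), C(CH3)(homoprenyl).
2. Enabling feature: the lactone bond C9(=O)–O–C3 next to the acidic β-diketone C1–H is the scar of a retro-Claisen fragmentation. With C9 put back on C1 (O3 not yet present), the furandione and the eight-membered carbocycle become the bicyclo[3.3.1]nonane-2,4,9-trione of hyperforin. There C1–C8 and C3–C4 are bonds of six-membered rings B (C1, C9, C5–C8) and A (C1–C5, C9).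
3. Key disconnection: bicyclic trione ⇒ acyclic triketo ester 9 (one stereocentre, C5). Forward, ring B closes first by a PhSe+-triggered cation–enol cyclisation (C1–C8, anti across the (E)-geranyl olefin, selenium standing in for the C7 prenyl group as the prenyl cation does in the biosynthesis). Ring A then closes by Dieckmann condensation (C3–C4) in the same flask.
4. After the key step: Se → allyl at C7 (Keck), allyl → prenyl (cross-metathesis) gives hyperforin. Enolate hydroxylation at C3 then starts the biomimetic hemiketalisation/retro-Claisen fragmentation, which removes the temporary C1–C9 bond and leaves the five-membered lactone and the eight-membered carbocycle.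
5. Compound 9 comes from methyl acetoacetate and geranyl bromide by auxiliary-controlled allylation (sets C5) and two C-acylations.

Key step: step 6

Remark: C1 of the target lies between two ketone groups and is configurationally labile; the (R) configuration drawn is taken to be the more stable one, reached on equilibration during the last work-up.
Remark: D-valine tert-butyl ester with HMPA is assumed to direct allyl bromide to the face of the lithio-enamine that gives (S)-7; were the sense opposite, the L-valine ester would be used.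
Remark: 1,3-diketones and the 2-acyl-1,3-diketone 9 are enolised; they are drawn as keto forms or as one enol tautomer.

**Route**

Step 1
Reactants: 1 methyl acetoacetate; 2 geranyl bromide
Product: 3 methyl (4E)-2-acetyl-5,9-dimethyldeca-4,8-dienoate (racemic)
Conditions: NaH, THF, 0 °C to rt
Reagents that add atoms: none
Why: Acetoacetic ester alkylation (SN2 of the sodium enolate on the primary allylic bromide); the new stereocentre is racemic and becomes sp2 in step 2.

Step 2
Reactants: 3 methyl (4E)-2-acetyl-5,9-dimethyldeca-4,8-dienoate; 4 D-valine tert-butyl ester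
Product: 5 methyl (2Z,4E)-2-[1-[[(2R)-1-(tert-butoxy)-3-methyl-1-oxobutan-2-yl]amino]ethylidene]-5,9-dimethyldeca-4,8-dienoate
Conditions: BF3·OEt2 (cat.), benzene, reflux, Dean–Stark
Reagents that add atoms: none
Why: Acid-catalysed condensation of a β-keto ester with a primary amine should give the hydrogen-bonded (Z)-β-enamino ester, which carries the chiral auxiliary next to the future quaternary carbon C5.

Step 3
Reactants: 5 enamino ester
Product: 7 methyl (2S,4E)-2-acetyl-5,9-dimethyl-2-(prop-2-en-1-yl)deca-4,8-dienoate, via ketimine 6 (not isolated)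
Conditions: LiN(i-Pr)2, toluene, −78 °C; HMPA; CH2=CHCH2Br, −78 to −45 °C; then aq. AcOH–NaOAc, THF, rt
Reagents that add atoms: allyl bromide (C=CCBr); water (O)
Why: Alkylation of the chelated lithio-enamine (aza-enolate) of an α-substituted β-keto ester is a known auxiliary-controlled route to α-quaternary β-keto esters; the isopropyl group of the valine ester blocks one face of the chelate and sets C5, and mild aqueous acid hydrolyses ketimine 6 and returns the auxiliary.

Step 4
Reactants: 7 methyl (2S,4E)-2-acetyl-5,9-dimethyl-2-(prop-2-en-1-yl)deca-4,8-dienoate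
Product: 8 methyl (2S,4E)-5,9-dimethyl-2-(4-methyl-3-oxopentanoyl)-2-(prop-2-en-1-yl)deca-4,8-dienoate
Conditions: MgBr2·OEt2, i-Pr2NEt, 1-(2-methylpropanoyl)-1H-benzotriazole, CH2Cl2, rt
Reagents that add atoms: 1-(2-methylpropanoyl)-1H-benzotriazole (CC(C)C(=O)n1nnc2ccccc21)
Why: Soft enolisation (magnesium chelate, amine base) of the methyl ketone, the only enolisable position, and C-acylation by the acylbenzotriazole is a Claisen-type synthesis of 1,3-diketones; no stereocentre is touched.

Step 5
Reactants: 8 methyl (2S,4E)-5,9-dimethyl-2-(4-methyl-3-oxopentanoyl)-2-(prop-2-en-1-yl)deca-4,8-dienoate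
Product: 9 methyl (2S,4E)-5,9-dimethyl-2-[2-(2-methylpropanoyl)-3-oxohept-6-enoyl]-2-(prop-2-en-1-yl)deca-4,8-dienoate
Conditions: MgCl2, pyridine, CH2=CHCH2CH2COCl, CH2Cl2, 0 °C to rt
Reagents that add atoms: pent-4-enoyl chloride (C=CCCC(Cl)=O)
Why: C-Acylation of the magnesium chelate of a 1,3-diketone with an acid chloride should give the enolised 2-acyl-1,3-diketone; C1 is part of the enol and not stereogenic.

Step 6
Reactants: 9 triketo ester
Product: 11 4-hydroxy-6-methyl-6-(4-methylpent-3-en-1-yl)-5-(2-methylpropanoyl)-7-(phenylselanyl)-1,3-di(prop-2-en-1-yl)bicyclo[3.3.1]non-3-ene-2,9-dione (ring configuration of hyperforin and PhSe exo), via cyclohexanone selenide 10 (not isolated)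
Conditions: N-(phenylseleno)phthalimide, Me3SiOTf (cat.), CH2Cl2, −78 to −20 °C; then LiN(SiMe3)2 (excess), THF, −78 to 0 °C; aq. NH4Cl
Reagents that add atoms: N-(phenylseleno)phthalimide (O=C1c2ccccc2C(=O)N1[Se]c1ccccc1)
Why: Proposed new method: PhSe+ is transferred from N-(phenylseleno)phthalimide to the trisubstituted C7=C8 olefin, the seleniranium ion is opened at its tertiary carbon C8 by the enol carbon C1 of the 2-acyl-1,3-diketone (O-attack is reversible under the acid), and LiN(SiMe3)2 then deprotonates C3 of ketone 10, whose enolate acylates the 1,3-diaxial ester carbon C4 with loss of methoxide. The closest known reaction types are the N-(phenylseleno)phthalimide-induced carbocyclisation of alkenyl β-dicarbonyl compounds, the biomimetic cation–enol ring closure of prenylated acylphloroglucinol triketones and the Dieckmann condensation; their one-flask merger on an acyclic triketone is new. Ring B closes 6-endo-trig (C1 to C8) and ring A 6-exo-trig (C3 to C4). C7 and C8 are set by anti addition across the (E)-olefin in a chair in which the homoprenyl chain (trans to C6) becomes equatorial, the methyl group axial and selenium equatorial, and the same chair, with the C5 allyl group equatorial and the smaller ester axial, relays the configuration of C5; at C1 the bulkier 2-methylpropanoyl group should take the equatorial site away from the quaternary C5, so the pentenoyl arm is axial and cis to the ester. The step needs C1 and not C3 to attack C8, which is secured by closing ring B before C3 becomes an enol carbon, and it needs selenium activation of C7=C8 rather than of the monosubstituted olefins or the distal trisubstituted olefin, which is secured by the higher nucleophilicity of that olefin, the tertiary terminus it offers and the reversibility of selenium transfer with an enol in reach only there.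

Step 7
Reactants: 11 bicyclic selenide
Product: 12 4-hydroxy-6-methyl-6-(4-methylpent-3-en-1-yl)-5-(2-methylpropanoyl)-1,3,7-tri(prop-2-en-1-yl)bicyclo[3.3.1]non-3-ene-2,9-dione (configuration of hyperforin)
Conditions: CH2=CHCH2SnBu3 (neat, large excess), AIBN (cat.), 80 °C
Reagents that add atoms: allyltributylstannane (C=CC[Sn](CCCC)(CCCC)CCCC)
Why: Keck radical allylation of the secondary phenyl selenide: the C7 radical should take the allyl group on its exo lobe because the endo lobe points at C3 of ring A, which gives the equatorial (hyperforin) configuration; the same shielding, and the trans ring fusion otherwise required, disfavour 5-exo closure onto the homoprenyl olefin, and neat stannane favours the intermolecular path.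

Step 8
Reactants: 12 tri-allyl trione
Product: 13 hyperforin, (1R,5S,6R,7S)-4-hydroxy-6-methyl-1,3,7-tris(3-methylbut-2-en-1-yl)-6-(4-methylpent-3-en-1-yl)-5-(2-methylpropanoyl)bicyclo[3.3.1]non-3-ene-2,9-dione
Conditions: second-generation Grubbs catalyst (cat.), 2-methylbut-2-ene (large excess), CH2Cl2, 40 °C
Reagents that add atoms: 2-methylbut-2-ene (CC=C(C)C)
Why: Olefin cross-metathesis of the three monosubstituted allyl groups with 2-methylbut-2-ene (the excess suppresses ring-closing metathesis) should convert each into a prenyl group while the trisubstituted homoprenyl olefin stays inert; no stereocentre is touched.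

Step 9
Reactants: 13 hyperforin
Product: 16 (1R,3S,4R,5R,7S)-4-methyl-1,3,7-tris(3-methylbut-2-en-1-yl)-4-(4-methylpent-3-en-1-yl)-5-(2-methylpropanoyl)-8-oxabicyclo[5.2.1]decane-6,9,10-trione (target), via hydroxy trione 14 (not isolated), via hemiketal 15 (not isolated)
Conditions: KN(SiMe3)2, THF, −78 °C; 3-phenyl-2-(phenylsulfonyl)oxaziridine, −78 to 0 °C; AcOH
Reagents that add atoms: 3-phenyl-2-(phenylsulfonyl)oxaziridine (O=S(=O)(c1ccccc1)N1OC1c1ccccc1)
Why: Enolate hydroxylation by the N-sulfonyloxaziridine should occur at C3 from the face syn to the C9 carbonyl (the other face is covered by ring B), after which the C3 alkoxide 14 adds across ring A to C9 (hemiketal 15) and expels the doubly stabilised C1 enolate in a retro-Claisen fragmentation that copies the presumed biogenesis from hyperforin; C3 is fixed by the bridging lactone and C1 by protonation to the more stable epimer.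

**Compound list**

1 | methyl acetoacetate | CC(=O)CC(=O)OC | starting material
2 | geranyl bromide, (2E)-1-bromo-3,7-dimethylocta-2,6-diene | CC(C)=CCC/C(C)=C/CBr | starting material
3 | methyl (4E)-2-acetyl-5,9-dimethyldeca-4,8-dienoate (racemic) | CC(=O)C(C/C=C(\C)CCC=C(C)C)C(=O)OC | intermediate
4 | D-valine tert-butyl ester | CC(C)[C@@H](N)C(=O)OC(C)(C)C | starting material
5 | methyl (2Z,4E)-2-[1-[[(2R)-1-(tert-butoxy)-3-methyl-1-oxobutan-2-yl]amino]ethylidene]-5,9-dimethyldeca-4,8-dienoate | C/C(N[C@H](C(C)C)C(=O)OC(C)(C)C)=C(/C(=O)OC)C/C=C(\C)CCC=C(C)C | intermediate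
6 | methyl (2S,4E)-2-[1-[[(2R)-1-(tert-butoxy)-3-methyl-1-oxobutan-2-yl]imino]ethyl]-5,9-dimethyl-2-(prop-2-en-1-yl)deca-4,8-dienoate (ketimine, not isolated) | CC(=N[C@H](C(C)C)C(=O)OC(C)(C)C)[C@](CC=C)(C/C=C(\C)CCC=C(C)C)C(=O)OC | intermediate
7 | methyl (2S,4E)-2-acetyl-5,9-dimethyl-2-(prop-2-en-1-yl)deca-4,8-dienoate | CC(=O)[C@](CC=C)(C/C=C(\C)CCC=C(C)C)C(=O)OC | intermediate
8 | methyl (2S,4E)-5,9-dimethyl-2-(4-methyl-3-oxopentanoyl)-2-(prop-2-en-1-yl)deca-4,8-dienoate | CC(C)C(=O)CC(=O)[C@](CC=C)(C/C=C(\C)CCC=C(C)C)C(=O)OC | intermediate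
9 | methyl (2S,4E)-5,9-dimethyl-2-[2-(2-methylpropanoyl)-3-oxohept-6-enoyl]-2-(prop-2-en-1-yl)deca-4,8-dienoate (enolised; drawn as triketone) | CC(C)C(=O)C(C(=O)CCC=C)C(=O)[C@](CC=C)(C/C=C(\C)CCC=C(C)C)C(=O)OC | intermediate
10 | methyl 4-methyl-4-(4-methylpent-3-en-1-yl)-3-(2-methylpropanoyl)-2-oxo-3-(pent-4-enoyl)-5-(phenylselanyl)-1-(prop-2-en-1-yl)cyclohexane-1-carboxylate; ester and pentenoyl groups cis-diaxial; allyl, 2-methylpropanoyl, 4-methylpent-3-enyl and PhSe groups equatorial (not isolated) | CC(C)C(=O)[C@]1(C(=O)CCC=C)C(=O)[C@@](CC=C)(C(=O)OC)C[C@H]([Se]c2ccccc2)[C@@]1(C)CCC=C(C)C | intermediate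
11 | 4-hydroxy-6-methyl-6-(4-methylpent-3-en-1-yl)-5-(2-methylpropanoyl)-7-(phenylselanyl)-1,3-di(prop-2-en-1-yl)bicyclo[3.3.1]non-3-ene-2,9-dione, ring configuration of hyperforin, PhSe exo | CC(C)C(=O)[C@]12C(O)=C(CC=C)C(=O)[C@](CC=C)(C1=O)C[C@H]([Se]c1ccccc1)[C@@]2(C)CCC=C(C)C | intermediate
12 | 4-hydroxy-6-methyl-6-(4-methylpent-3-en-1-yl)-5-(2-methylpropanoyl)-1,3,7-tri(prop-2-en-1-yl)bicyclo[3.3.1]non-3-ene-2,9-dione, configuration of hyperforin | CC(C)C(=O)[C@]12C(O)=C(CC=C)C(=O)[C@](CC=C)(C1=O)C[C@H](CC=C)[C@@]2(C)CCC=C(C)C | intermediate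
13 | hyperforin, (1R,5S,6R,7S)-4-hydroxy-6-methyl-1,3,7-tris(3-methylbut-2-en-1-yl)-6-(4-methylpent-3-en-1-yl)-5-(2-methylpropanoyl)bicyclo[3.3.1]non-3-ene-2,9-dione | CC(C)C(=O)[C@]12C(O)=C(CC=C(C)C)C(=O)[C@](CC=C(C)C)(C1=O)C[C@H](CC=C(C)C)[C@@]2(C)CCC=C(C)C | intermediate
14 | 3-hydroxy-6-methyl-1,3,7-tris(3-methylbut-2-en-1-yl)-6-(4-methylpent-3-en-1-yl)-5-(2-methylpropanoyl)bicyclo[3.3.1]nonane-2,4,9-trione, hydroxyl on the face of ring A that faces the C-9 carbonyl (formed as potassium alkoxide, not isolated) | CC(C)C(=O)[C@]12C(=O)[C@@](O)(CC=C(C)C)C(=O)[C@](CC=C(C)C)(C1=O)C[C@H](CC=C(C)C)[C@@]2(C)CCC=C(C)C | intermediate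
15 | hemiketal of 14: the C-3 oxygen bonded to C-9, which carries a hydroxyl group (oxygen bridge across ring A; not isolated) | CC(C)C(=O)[C@]12C(=O)[C@]3(CC=C(C)C)O[C@@]1(O)[C@@](CC=C(C)C)(C3=O)C[C@H](CC=C(C)C)[C@@]2(C)CCC=C(C)C | intermediate
16 | (1R,3S,4R,5R,7S)-4-methyl-1,3,7-tris(3-methylbut-2-en-1-yl)-4-(4-methylpent-3-en-1-yl)-5-(2-methylpropanoyl)-8-oxabicyclo[5.2.1]decane-6,9,10-trione | CC(C)=CCC[C@]1(C)[C@@H](CC=C(C)C)C[C@@]2(CC=C(C)C)C(=O)O[C@@](CC=C(C)C)(C(=O)[C@H]1C(=O)C(C)C)C2=O | target

**Totals**

Total step count: 9. Longest linear sequence: 9 steps (from methyl acetoacetate 1).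

**Steps most likely to fail**

Step 6 (bears the label). Selenium may be taken up at the monosubstituted olefins or at the distal trisubstituted olefin; the enol oxygen may capture the seleniranium ion instead of C1; C1 may form as the epimer whose pentenoyl arm is equatorial and cannot close ring A; the non-enolisable triketone may undergo retro-Claisen cleavage under base. The fallback sets out from 9 and comes back at 11, using known reaction types as separate, isolated steps. Kinetic seleno-etherification (N-(phenylseleno)phthalimide, ZnI2 cat., CH2Cl2) should give the O-cyclised dihydropyran enol ether F1. Acid-induced O-to-C transfer (SnCl4, CH2Cl2, −78 °C) should convert it into ketone 10, which is now isolated and freed from its C1 epimer. Dieckmann condensation of pure 10 with KOt-Bu in THF should then give 11.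

Step 7. The C7 radical may cyclise onto the homoprenyl olefin (5-exo) or be reduced before allyl transfer. The fallback avoids a C7 radical; it sets out from 10 (isolated as above) and comes back at 12. Oxidation of the selenide with H2O2 and syn-elimination of the selenoxide should give the cyclohex-5-enone F2. A thermal Cope rearrangement (toluene, heat) should move the allyl group of C5 suprafacially to C7 and give the conjugated alkylidene β-keto ester F3. Conjugate reduction with [(Ph3P)CuH]6 and C-allylation of the resulting β-keto ester enolate with allyl bromide, anti to the axial acyl group on C1, should give the C7-allyl analogue of 10, F4. Dieckmann condensation (LiN(SiMe3)2, THF) should then give 12.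

Step 9. The oxaziridine may oxidise elsewhere, hydroxylation may stop at a hydroxy trione that does not fragment, or fragmentation may take another C–C bond. The fallback sets out from 13 and comes back at 16, separating oxidation from fragmentation. The potassium enolate of 13 is silyloxylated with Me3SiOOSiMe3 to the isolable 3-(trimethylsilyloxy) trione F5. Bu4NF in THF should then free the C3 alkoxide under aprotic conditions, and this enters the same hemiketal/retro-Claisen sequence to 16.

Further compounds
F1 | step 6 | methyl 2-methyl-2-(4-methylpent-3-en-1-yl)-6-[1-(2-methylpropanoyl)-2-oxohex-5-en-1-ylidene]-3-(phenylselanyl)-5-(prop-2-en-1-yl)oxane-5-carboxylate (O-cyclised enol ether) | COC(=O)[C@@]1(CC=C)C[C@H]([Se]c2ccccc2)[C@@](C)(CCC=C(C)C)OC1=C(C(=O)C(C)C)C(=O)CCC=C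
F2 | step 7 | methyl 4-methyl-4-(4-methylpent-3-en-1-yl)-3-(2-methylpropanoyl)-2-oxo-3-(pent-4-enoyl)-1-(prop-2-en-1-yl)cyclohex-5-ene-1-carboxylate | CC(C)C(=O)[C@]1(C(=O)CCC=C)C(=O)[C@@](CC=C)(C(=O)OC)C=C[C@@]1(C)CCC=C(C)C
F3 | step 7 | methyl 4-methyl-4-(4-methylpent-3-en-1-yl)-5-(2-methylpropanoyl)-6-oxo-5-(pent-4-enoyl)-3-(prop-2-en-1-yl)cyclohex-1-ene-1-carboxylate | CC(C)C(=O)[C@]1(C(=O)CCC=C)C(=O)C(C(=O)OC)=C[C@H](CC=C)[C@@]1(C)CCC=C(C)C
F4 | step 7 | methyl 4-methyl-4-(4-methylpent-3-en-1-yl)-3-(2-methylpropanoyl)-2-oxo-3-(pent-4-enoyl)-1,5-di(prop-2-en-1-yl)cyclohexane-1-carboxylate | CC(C)C(=O)[C@]1(C(=O)CCC=C)C(=O)[C@@](CC=C)(C(=O)OC)C[C@H](CC=C)[C@@]1(C)CCC=C(C)C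
F5 | step 9 | 6-methyl-1,3,7-tris(3-methylbut-2-en-1-yl)-6-(4-methylpent-3-en-1-yl)-5-(2-methylpropanoyl)-3-(trimethylsilyloxy)bicyclo[3.3.1]nonane-2,4,9-trione | CC(C)C(=O)[C@]12C(=O)[C@@](O[Si](C)(C)C)(CC=C(C)C)C(=O)[C@](CC=C(C)C)(C1=O)C[C@H](CC=C(C)C)[C@@]2(C)CCC=C(C)C
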